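## Structural features

The target is a (3S)-isoflavanone: a chroman-4-one (benzene ring A fused to pyranone ring C) that carries at C3 a 2,2-dimethyl-2H-chromene unit (ring B with its fused pyran), joined through chromene C6. Ring A is a 1,3,5-trioxygenated benzene whose three oxygens are all different: methoxy at C5, free hydroxyl at C7 and the ring ether oxygen at C8a; the first and last flank C4a, which bears the C4 carbonyl. C3 is the only stereocentre and has no stereogenic neighbour in the target. It is benzylic and alpha to the C4 ketone, so it epimerises through the enol once the ketone exists. Other fragile groups are the cis-styrenyl double bond of the chromene (acid, hydrogenation, oxidants, short-wavelength light), the two phenols and, in every C4 carbinol intermediate, a 2,4,6-trioxygenated benzylic C–O bond that ionises easily. The real difficulty is twofold: placing three different oxygens around ring A without selective alkylation of a phloroglucinol, and installing and keeping the configuration at C3. The key step exploits the oxygen pattern of ring A: it builds the ring itself (bonds C4a–C8a, C5–C6, C8–C8a) from a diazoketone that brings C6–C8 with the C7 oxygen and an ynol ether that brings C4a and C5 with the methoxy group, while the C8a oxygen comes from the ketene carbonyl. C4 is carried as a carbinol, so C3 is not enolisable until the second-last step.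

## Logic of the disconnections

36 to 35. The two phenolic O–Si bonds are cut last. The C7 and C3' hydroxyls must stay masked through ring closure and oxidation, and one fluoride treatment frees both. No skeletal simplification results, but 35 tolerates every earlier oxidant and activating reagent. The forward step must remove silicon without generating base, because C3 of 35 is enolisable.

35 to 34. The C4 carbonyl is taken back to a carbinol. While C4 is sp3, C3 is an ordinary benzylic methine, so all earlier steps are free of the epimerisation problem. The cost is an uncontrolled centre at C4, harmless because both epimers of 34 give 35. The oxidation must be neutral and spare the chromene alkene.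

34 to 33. The O1–C2 bond of ring C is cut. This returns the free phenol that the ring A synthesis delivers, plus a primary alcohol on an open chain. The forward closure must activate the primary C2 hydroxyl in preference to the hindered benzylic C4 hydroxyl and must not ionise C4.

33 to 32. The two aliphatic O–Si bonds (on the C2 and C4 oxygens) are cut together. Both oxygens must be capped while a ketene is in the flask. Giving both the same labile triethylsilyl group lets one mild hydrolysis free them while the bulkier aryl silyl ethers stay. A robust silyl group on the C4 oxygen would later need acid strong enough to ionise this benzylic position and eliminate towards C3. The forward step must be correspondingly mild.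

32 to 22 and 27. Ring A is removed whole by cutting C4a–C8a, C5–C6 and C8–C8a. Each oxygen then comes from a different source: methoxy from 22, silyloxy from 27, the free phenol from the ketene carbonyl. The gain is the largest in the route: an aromatic ring with three distinct oxygens becomes a four-carbon diazoketone and an alkyne. The forward step needs one regiochemistry in the ketene–alkyne cycloaddition, light that the chromene does not absorb, and a C3 centre that cannot enolise (secured by the C4 carbinol). The ketene that forms in the flask, 28, carries its silyloxy group on the carbon next to the ketene CH, which is what places that oxygen at C7.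

27 to 24 to 23. The C=N2 bond and then the enol O–Si bond are cut, which leads back to 23, a symmetrical four-carbon unit. The forward diazo transfer must work on a methyl ketone next to a silyl enol ether, which calls for transient trifluoroacetyl activation.

22 to 18 and 19. The C4–C(sp) bond and the C4 O–Si bond are cut. The methoxyalkyne arrives as acetylide 20, made in the flask from 19, and what remains is 18, a three-carbon unit that carries ring B and C3. The addition must outrun enolisation of the alpha-aryl aldehyde, and the alkoxide must be silylated in the flask because the free alkoxyethynyl carbinol rearranges with traces of acid.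

18 to 17 to 16 to 15 to 13. In turn: the aldehyde oxidation level, the acyl–auxiliary bond, the C2 O–Si bond and finally the C2–C3 bond are cut. The last cut removes a one-carbon electrophile and leaves 13, whose chain has no stereocentre. The forward hydroxymethylation must set C3 by auxiliary control. The C2 oxygen must be silylated before the auxiliary is removed, because otherwise the two hydroxymethyl arms would become identical and C3 would cease to be a stereocentre.

13 to 10 and 11. The N–acyl bond is cut, giving 10 and 11. The only demand is clean acylation without harm to the chromene.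

10 to 9 to 7. The benzylic C–C bond to the carboxyl carbon is cut (one-carbon homologation of an aldehyde). This moves the problem to 7, whose formyl group also controls the regiochemistry of the next disconnection. The forward steps must homologate and oxidise without touching the chromene alkene.

7 to 4 to 3 to 1 and 2. The pyran ring of the chromene is opened (aryl C–C bond and the vinyl C=C bond, via a propargyl ether), then the aryl O–Si bond and the aryl O–C(propargyl) bond are cut. This leads to 1 and 2. The alkylation must take place only at the hydroxyl para to the formyl group, and the rearrangement only at the single free ortho position.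

## Other disconnections considered

Alternative 1: The cut runs through C3–C4 and O1–C2, removing all of ring C and separating rings A and B as benzodioxinone A1 and styryl enol ether A2. Forward, light induces cycloreversion of A1 to the quinoketene A3. The electron-rich alkene of A2 adds across its acylketene unit (benzylic carbon to the ketene carbon, phenolic oxygen to the methoxy-bearing carbon), and beta-elimination of the methoxy group gives isoflavone A4.
- In favour: two simple aromatic halves are joined in one convergent operation; no diazo compound or ynol ether is needed; the enol ether polarity leaves no regiochemical doubt. On convergence and step count to the full skeleton this alternative is the better one.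
- Against: A4 is flat at C3, so the stereocentre would still have to be made by an enantioselective 1,4-reduction of C2=C3. That reduction must spare the chromene alkene (which itself still has to be formed from the propargyl ether group by thermal rearrangement) and delivers the centre directly in its epimerisable alpha-keto form. Ring A of A1 still needs three differentiated oxygens by selective protection. Capture of a short-lived ketene by a weakly nucleophilic alkene competes with ketene self-reaction.
- Comparison: the chosen plan solves the ring A oxygen pattern by construction, where this one relies on protecting groups. Mechanistically both depend on a photogenerated ketene with similar uncertainty in the bimolecular capture. In step economy the alternative is shorter to the skeleton but less certain in the stereochemical end game; the chosen plan fixes C3 early and keeps it non-enolisable.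

Alternative 2: The cut is C2–C3. The precursor is the alpha-diazo ketone A5, whose ring A carries two equivalent ortho methoxy groups. A chiral dirhodium tetracarboxylate such as Rh2(PTTL)4 (divalent rhodium; the enantiomer that furnishes the 3S ketone) would generate the carbene at C3. Insertion into a C–H bond of either methoxy group would form C2–C3, close ring C and set C3 in one step, giving A6.
- In favour: it is the shortest end game conceivable, clearly better in step count. The two methoxy groups are equivalent, so ring A needs no oxygen differentiation beyond the C7 silyl ether; in this respect it is simpler than the chosen plan. A5 is reachable by classical acylation and diazo transfer.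
- Against: an ortho oxygen can attack the carbene to give a five-membered oxonium ylide, and a 1,2-methyl shift would then divert the material into a five-membered ring. Cyclopropanation of the chromene alkene and addition to the aromatic rings also compete. Six-membered C–H insertion of a ketone-substituted aryl carbene with high enantioselectivity is less established than five-membered insertion. The stereocentre is born alpha to the ketone and can enolise at once.
- Comparison: structurally equal or better (symmetrical ring A precursor). Mechanistically riskier in chemoselectivity than the ketene–ynol ether union, whose polarity match is strong. Better in step economy, but worse in how securely C3 is set and kept.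

Alternative 3: The cut is C3–C4. The precursor A7 is an aroyl chloride whose ortho oxygen (O1) already carries C2 and the racemic benzylic chloride at C3. The precatalyst NiBr2(dme) (divalent nickel) with a chiral bis(oxazoline) ligand and manganese powder as reductant would couple the acyl and benzylic carbons within the molecule. This would form C3–C4, close ring C and funnel both enantiomers of the chloride into the (S)-configured isoflavanone bis-silyl ether A8.
- In favour: it is enantioconvergent, needing no auxiliary. The conditions are reducing and non-basic, designed to preserve alpha-aryl ketone stereocentres; here it is better than the chosen plan in how gently the centre is created. O1–C2 comes from a simple phenol alkylation, and the ketone appears at the right oxidation level, saving the late oxidation.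
- Against: the reaction type is established between two molecules, not as a ring closure, and cyclisation changes the geometry on which enantioselection rests. The benzylic chloride of A7 is para-alkoxy-activated and beta-aryloxy-substituted, so ionisation, elimination and beta-aryloxy loss from a benzylic nickel or radical intermediate are all easy. An acid chloride and a labile secondary chloride must coexist. The benzylic radical could add to the chromene alkene. Ring A again needs three distinct oxygens by selective protection.
- Comparison: structurally it leaves the ring A problem unsolved, as in alternative 1. Mechanistically it is elegant but extends a known coupling to an untested ring-forming case, whereas the chosen key step stays within its known substrate class. Step economy is equal or slightly better; stereochemical security is lower during precursor handling and potentially higher at the moment the ketone forms, which is the point where A8 would have the advantage.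

Key step: step 14

Remark on the chemistry: C4 is formed without stereocontrol in step 11 and is carried as a mixture of two epimers (21, 22, 29 to 34), because step 17 turns it into the carbonyl carbon. All aryl silyl ethers are triisopropylsilyl and both aliphatic silyl ethers triethylsilyl. Compounds 1, 2, 11, 19 and 23 are taken as commercially available.

## Route

Step 1
Reactants: 1 3,4-dihydroxybenzaldehyde; 2 3-chloro-3-methylbut-1-yne
Product: 3 3-hydroxy-4-[(2-methylbut-3-yn-2-yl)oxy]benzaldehyde
Conditions: K2CO3 (1.05 equiv), KI (cat.), CuI (cat.), DMF, 60 °C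
Reagents that add atoms: none
Why: Copper-assisted O-alkylation of a phenol by a tertiary propargylic chloride. With one equivalent of mild base only the more acidic hydroxyl para to the formyl group is deprotonated, so the ether should form at O4.

Step 2
Reactants: 3 3-hydroxy-4-[(2-methylbut-3-yn-2-yl)oxy]benzaldehyde
Product: 4 4-[(2-methylbut-3-yn-2-yl)oxy]-3-(triisopropylsilyloxy)benzaldehyde
Conditions: TIPSCl, imidazole, DMF, rt
Reagents that add atoms: chlorotriisopropylsilane, CC(C)[Si](Cl)(C(C)C)C(C)C
Why: Imidazole-promoted silylation of a phenol. The bulky silyl group is chosen to survive 190 °C, a lithium acetylide and mild aqueous acid later.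

Step 3
Reactants: 4 4-[(2-methylbut-3-yn-2-yl)oxy]-3-(triisopropylsilyloxy)benzaldehyde
Product: 7 2,2-dimethyl-8-(triisopropylsilyloxy)-2H-chromene-6-carbaldehyde, via allenylphenol 5 (not isolated), via o-quinone methide 6 (not isolated)
Conditions: PhNEt2, 190 °C
Reagents that add atoms: none
Why: Aryl propargyl ether Claisen rearrangement to the only free ortho position gives 5. A 1,5-hydrogen shift gives 6, and oxa-6π electrocyclisation closes the 2,2-dimethylchromene; the other ortho position is blocked by the silyloxy group.

Step 4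
Reactants: 7 2,2-dimethyl-8-(triisopropylsilyloxy)-2H-chromene-6-carbaldehyde
Product: 9 2-[2,2-dimethyl-8-(triisopropylsilyloxy)-2H-chromen-6-yl]acetaldehyde, via enol ether 8 (not isolated)
Conditions: MeOCH2PPh3Cl, KOt-Bu, THF, 0 °C; then 7, 0 °C to rt; then 2 M HCl, 40 °C
Reagents that add atoms: (methoxymethyl)triphenylphosphonium chloride, COC[P+](c1ccccc1)(c1ccccc1)c1ccccc1.[Cl-]; water, O
Why: Wittig methoxymethylenation gives 8, and dilute acid hydrolyses the enol ether in the same flask to the homologous aldehyde. The chromene alkene and the aryl silyl ether should tolerate the short exposure; 9 is used crude.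

Step 5
Reactants: 9 2-[2,2-dimethyl-8-(triisopropylsilyloxy)-2H-chromen-6-yl]acetaldehyde
Product: 10 2-[2,2-dimethyl-8-(triisopropylsilyloxy)-2H-chromen-6-yl]acetic acid
Conditions: NaClO2, NaH2PO4, 2-methylbut-2-ene, t-BuOH/H2O, 0 °C to rt
Reagents that add atoms: sodium chlorite, [Na+].[O-]Cl=O
Why: Pinnick oxidation. The alkene scavenger removes HOCl, so the chromene double bond and the electron-rich ring should not be chlorinated.

Step 6
Reactants: 10 2-[2,2-dimethyl-8-(triisopropylsilyloxy)-2H-chromen-6-yl]acetic acid; 11 (R)-4-benzyloxazolidin-2-one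
Product: 13 (R)-4-benzyl-3-{2-[2,2-dimethyl-8-(triisopropylsilyloxy)-2H-chromen-6-yl]acetyl}oxazolidin-2-one, via mixed pivalic anhydride 12 (not isolated)
Conditions: PivCl, Et3N, THF, −20 °C; then LiCl, 11, −20 °C to rt
Reagents that add atoms: none
Why: N-acylation of the oxazolidinone through the mixed anhydride under LiCl/amine activation. Attack occurs at the less hindered arylacetyl carbonyl, and no strong base touches the chromene.

Step 7
Reactants: 13 (R)-4-benzyl-3-{2-[2,2-dimethyl-8-(triisopropylsilyloxy)-2H-chromen-6-yl]acetyl}oxazolidin-2-one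
Product: 15 (R)-4-benzyl-3-{(2S)-2-[2,2-dimethyl-8-(triisopropylsilyloxy)-2H-chromen-6-yl]-3-hydroxypropanoyl}oxazolidin-2-one, via chlorotitanium enolate 14 (not isolated)
Conditions: TiCl4, i-Pr2NEt, CH2Cl2, 0 °C; then 1,3,5-trioxane, TiCl4, 0 °C
Reagents that add atoms: 1,3,5-trioxane, C1OCOCO1
Why: Evans asymmetric hydroxymethylation (titanium enolate aldol with formaldehyde from trioxane). The chelated Z-enolate 14 is attacked on the face opposite the benzyl group of the (R)-auxiliary, which sets the future C3 as S; the new CH2OH carbon is C2 and the imide carbonyl is the future C4.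

Step 8
Reactants: 15 (R)-4-benzyl-3-{(2S)-2-[2,2-dimethyl-8-(triisopropylsilyloxy)-2H-chromen-6-yl]-3-hydroxypropanoyl}oxazolidin-2-one
Product: 16 (R)-4-benzyl-3-{(2S)-2-[2,2-dimethyl-8-(triisopropylsilyloxy)-2H-chromen-6-yl]-3-(triethylsilyloxy)propanoyl}oxazolidin-2-one
Conditions: TESCl, imidazole, CH2Cl2, 0 °C
Reagents that add atoms: chlorotriethylsilane, CC[Si](Cl)(CC)CC
Why: Silylation of the primary alcohol. It must precede removal of the auxiliary, because the free 2-aryl-1,3-diol would be achiral.

Step 9
Reactants: 16 (R)-4-benzyl-3-{(2S)-2-[2,2-dimethyl-8-(triisopropylsilyloxy)-2H-chromen-6-yl]-3-(triethylsilyloxy)propanoyl}oxazolidin-2-one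
Product: 17 (2R)-2-[2,2-dimethyl-8-(triisopropylsilyloxy)-2H-chromen-6-yl]-3-(triethylsilyloxy)propan-1-ol
Conditions: LiBH4, MeOH (1 equiv), THF, 0 °C
Reagents that add atoms: none
Why: Reductive cleavage of the N-acyloxazolidinone gives the primary alcohol and returns the auxiliary. Low temperature and a cold quench should keep the silyl group from migrating between the two oxygens, which would erode the configuration (the descriptor changes to R only through the priority rules).

Step 10
Reactants: 17 (2R)-2-[2,2-dimethyl-8-(triisopropylsilyloxy)-2H-chromen-6-yl]-3-(triethylsilyloxy)propan-1-ol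
Product: 18 (2S)-2-[2,2-dimethyl-8-(triisopropylsilyloxy)-2H-chromen-6-yl]-3-(triethylsilyloxy)propanal
Conditions: Dess–Martin periodinane, NaHCO3, CH2Cl2, 0 °C; used at once
Reagents that add atoms: none
Why: Dess–Martin oxidation under bicarbonate buffer is neutral and fast, which matters because the alpha-aryl aldehyde is configurationally labile. It is filtered and used immediately without chromatography.

Step 11
Reactants: 18 (2S)-2-[2,2-dimethyl-8-(triisopropylsilyloxy)-2H-chromen-6-yl]-3-(triethylsilyloxy)propanal; 19 2-chloro-1,1-dimethoxyethane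
Product: 22 (4S)-4-[2,2-dimethyl-8-(triisopropylsilyloxy)-2H-chromen-6-yl]-1-methoxy-3,5-bis(triethylsilyloxy)pent-1-yne (both C3 epimers; pentyne C3/C4/C5 are isoflavanone C4/C3/C2), via lithium methoxyacetylide 20 (not isolated), via lithium alkoxide 21 (not isolated)
Conditions: Et2NH, n-BuLi, THF, 0 °C (LiNEt2, 3 equiv per 19); 19 (2.5 equiv), 0 °C; then 18, −78 °C; then TESCl (excess), −78 to 0 °C
Reagents that add atoms: chlorotriethylsilane, CC[Si](Cl)(CC)CC
Why: Twofold elimination and deprotonation of the chloroacetal by the lithium amide gives the alkoxyacetylide 20. At −78 °C it should add to the aldehyde faster than it deprotonates it, and 21 is silylated in the flask so that the acid-labile alkoxyethynyl carbinol (prone to Meyer–Schuster rearrangement) is never handled. C4 forms as both epimers, which does not matter.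

Step 12
Reactants: 23 butane-2,3-dione
Product: 24 3-(triisopropylsilyloxy)but-3-en-2-one
Conditions: TIPSOTf (1.0 equiv), Et3N, CH2Cl2, 0 °C
Reagents that add atoms: triisopropylsilyl trifluoromethanesulfonate, CC(C)[Si](OS(=O)(=O)C(F)(F)F)(C(C)C)C(C)C
Why: Mono-enol silylation of a 1,2-diketone with a silyl triflate and amine base; one equivalent of the triflate limits bis-silylation.

Step 13
Reactants: 24 3-(triisopropylsilyloxy)but-3-en-2-one
Product: 27 1-diazo-3-(triisopropylsilyloxy)but-3-en-2-one, via lithium enolate 25 (not isolated), via trifluoroacetyl diketone 26 (not isolated)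
Conditions: LiN(SiMe3)2, THF, −78 °C; CF3CO2CH2CF3, −78 °C; aq. HCl work-up; then MsN3, Et3N, H2O (1 equiv), MeCN, rt
Reagents that add atoms: methanesulfonyl azide, CS(=O)(=O)N=[N+]=[N-]
Why: Detrifluoroacetylative diazo transfer. The kinetic enolate 25 is acylated to the activated 1,3-diketone 26, which accepts the diazo group from the sulfonyl azide and passes its trifluoroacetyl group to the sulfonamide. Direct transfer to the unactivated methyl ketone would not proceed, and the silyl enol ether is untouched.

Step 14
Reactants: 22 (4S)-4-[2,2-dimethyl-8-(triisopropylsilyloxy)-2H-chromen-6-yl]-1-methoxy-3,5-bis(triethylsilyloxy)pent-1-yne; 27 1-diazo-3-(triisopropylsilyloxy)but-3-en-2-one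
Product: 32 2-{(2S)-2-[2,2-dimethyl-8-(triisopropylsilyloxy)-2H-chromen-6-yl]-1,3-bis(triethylsilyloxy)propyl}-3-methoxy-5-(triisopropylsilyloxy)phenol (both C1 epimers of the propyl chain), via vinylketene 28 (not isolated), via vinylcyclobutenone 29 (not isolated), via dienylketene 30 (not isolated), via cyclohexadienone 31 (not isolated)
Conditions: 27 (1.3 equiv, in portions), degassed ClCH2CH2Cl, hν (365 nm LED), rt; then 80 °C
Reagents that add atoms: none
Why: Irradiation in the long-wavelength diazo band expels N2 from 27, and the Wolff shift of the silyloxyvinyl group gives ketene 28; the chromene of 22 absorbs at shorter wavelength and is not excited. The electron-rich ynol ether adds to 28 in a [2+2] cycloaddition in which the nucleophilic alkyne carbon remote from the methoxy group (the one bearing C4) bonds to the ketene carbonyl carbon, giving 29 with the C4 chain next to the carbonyl. Warming opens 29 by 4π electrocyclic cleavage to dienylketene 30, whose 6π electrocyclisation closes ring A as dienone 31, and enolisation gives phenol 32. This is the Danheiser benzannulation in its photochemical Wolff form with an alkoxyalkyne, a substrate class for which it is known. The [2+2] step forms C4a–C8a and C5–C6 and the 6π closure forms C8–C8a, so ring A is closed by electrocyclisation. No stereocentre is created; C3 is a spectator because C4 is a silylated carbinol, and the C4 epimers converge in step 17. The selectivities needed are the regiochemistry of the [2+2] step, secured by the polarisation of the ynol ether, and preference of the ketene for the alkyne over the chromene alkene, secured by the much higher nucleophilicity of the ynol ether. The modest excess of 27 limits acylation of the product phenol by surplus ketene.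

Step 15
Reactants: 32 2-{(2S)-2-[2,2-dimethyl-8-(triisopropylsilyloxy)-2H-chromen-6-yl]-1,3-bis(triethylsilyloxy)propyl}-3-methoxy-5-(triisopropylsilyloxy)phenol
Product: 33 2-{(2S)-2-[2,2-dimethyl-8-(triisopropylsilyloxy)-2H-chromen-6-yl]-1,3-dihydroxypropyl}-3-methoxy-5-(triisopropylsilyloxy)phenol (both C1 epimers)
Conditions: AcOH/THF/H2O (3:1:1), 0 °C to rt
Reagents that add atoms: none
Why: Acid-catalysed hydrolysis of alkyl triethylsilyl ethers; aryl triisopropylsilyl ethers are far slower under acid. In an aqueous medium any reversible ionisation at C4 returns the carbinol, and either epimer serves.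

Step 16
Reactants: 33 2-{(2S)-2-[2,2-dimethyl-8-(triisopropylsilyloxy)-2H-chromen-6-yl]-1,3-dihydroxypropyl}-3-methoxy-5-(triisopropylsilyloxy)phenol
Product: 34 (3S)-3-[2,2-dimethyl-8-(triisopropylsilyloxy)-2H-chromen-6-yl]-5-methoxy-7-(triisopropylsilyloxy)chroman-4-ol (both C4 epimers)
Conditions: PPh3, DIAD, THF, 0 °C to rt
Reagents that add atoms: none
Why: Mitsunobu etherification. The acidic phenol is the pronucleophile, the unhindered primary hydroxyl is activated in preference to the hindered benzylic one, and 6-exo-tet displacement at C2 closes ring C; C3 is not involved.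

Step 17
Reactants: 34 (3S)-3-[2,2-dimethyl-8-(triisopropylsilyloxy)-2H-chromen-6-yl]-5-methoxy-7-(triisopropylsilyloxy)chroman-4-ol
Product: 35 (3S)-3-[2,2-dimethyl-8-(triisopropylsilyloxy)-2H-chromen-6-yl]-5-methoxy-7-(triisopropylsilyloxy)chroman-4-one
Conditions: Dess–Martin periodinane, NaHCO3, CH2Cl2, 0 °C to rt
Reagents that add atoms: none
Why: Dess–Martin oxidation of the benzylic carbinol; both C4 epimers converge to one ketone. The buffered neutral medium should leave the now enolisable C3 and the chromene alkene untouched.

Step 18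
Reactants: 35 (3S)-3-[2,2-dimethyl-8-(triisopropylsilyloxy)-2H-chromen-6-yl]-5-methoxy-7-(triisopropylsilyloxy)chroman-4-one
Product: 36 (3S)-7-hydroxy-3-(8-hydroxy-2,2-dimethyl-2H-chromen-6-yl)-5-methoxychroman-4-one
Conditions: TBAF, AcOH (1:1), THF, 0 °C
Reagents that add atoms: none
Why: Fluoride cleavage of the two aryl silyl ethers. Acetic acid keeps the medium from turning basic, so the C3 centre alpha to the ketone should not epimerise; the chromene is inert to fluoride.

## Compound list

1 | 3,4-dihydroxybenzaldehyde | O=Cc1ccc(O)c(O)c1 | starting material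
2 | 3-chloro-3-methylbut-1-yne | CC(C)(Cl)C#C | starting material
3 | 3-hydroxy-4-[(2-methylbut-3-yn-2-yl)oxy]benzaldehyde | O=Cc1ccc(OC(C)(C)C#C)c(O)c1 | intermediate
4 | 4-[(2-methylbut-3-yn-2-yl)oxy]-3-(triisopropylsilyloxy)benzaldehyde | O=Cc1ccc(OC(C)(C)C#C)c(O[Si](C(C)C)(C(C)C)C(C)C)c1 | intermediate
5 | 4-hydroxy-3-(3-methylbuta-1,2-dien-1-yl)-5-(triisopropylsilyloxy)benzaldehyde (allenylphenol) | O=Cc1cc(C=C=C(C)C)c(O)c(O[Si](C(C)C)(C(C)C)C(C)C)c1 | intermediate
6 | 3-(3-methylbut-2-en-1-ylidene)-4-oxo-5-(triisopropylsilyloxy)cyclohexa-1,5-diene-1-carbaldehyde (o-quinone methide) | O=CC1=CC(=CC=C(C)C)C(=O)C(O[Si](C(C)C)(C(C)C)C(C)C)=C1 | intermediate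
7 | 2,2-dimethyl-8-(triisopropylsilyloxy)-2H-chromene-6-carbaldehyde | O=Cc1cc(O[Si](C(C)C)(C(C)C)C(C)C)c2c(c1)C=CC(C)(C)O2 | intermediate
8 | 6-(2-methoxyethenyl)-2,2-dimethyl-8-(triisopropylsilyloxy)-2H-chromene (E/Z mixture) | COC=Cc1cc(O[Si](C(C)C)(C(C)C)C(C)C)c2c(c1)C=CC(C)(C)O2 | intermediate
9 | 2-[2,2-dimethyl-8-(triisopropylsilyloxy)-2H-chromen-6-yl]acetaldehyde | O=CCc1cc(O[Si](C(C)C)(C(C)C)C(C)C)c2c(c1)C=CC(C)(C)O2 | intermediate
10 | 2-[2,2-dimethyl-8-(triisopropylsilyloxy)-2H-chromen-6-yl]acetic acid | OC(=O)Cc1cc(O[Si](C(C)C)(C(C)C)C(C)C)c2c(c1)C=CC(C)(C)O2 | intermediate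
11 | (R)-4-benzyloxazolidin-2-one | O=C1N[C@H](Cc2ccccc2)CO1 | starting material
12 | 2-[2,2-dimethyl-8-(triisopropylsilyloxy)-2H-chromen-6-yl]acetic pivalic anhydride | CC(C)(C)C(=O)OC(=O)Cc1cc(O[Si](C(C)C)(C(C)C)C(C)C)c2c(c1)C=CC(C)(C)O2 | intermediate
13 | (R)-4-benzyl-3-{2-[2,2-dimethyl-8-(triisopropylsilyloxy)-2H-chromen-6-yl]acetyl}oxazolidin-2-one | O=C(Cc1cc(O[Si](C(C)C)(C(C)C)C(C)C)c2c(c1)C=CC(C)(C)O2)N1[C@H](Cc2ccccc2)COC1=O | intermediate
14 | trichlorotitanium (Z)-enolate of 13 | Cl[Ti](Cl)(Cl)O/C(=C\c1cc(O[Si](C(C)C)(C(C)C)C(C)C)c2c(c1)C=CC(C)(C)O2)N1[C@H](Cc2ccccc2)COC1=O | intermediate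
15 | (R)-4-benzyl-3-{(2S)-2-[2,2-dimethyl-8-(triisopropylsilyloxy)-2H-chromen-6-yl]-3-hydroxypropanoyl}oxazolidin-2-one | O=C([C@@H](c1cc(O[Si](C(C)C)(C(C)C)C(C)C)c2c(c1)C=CC(C)(C)O2)CO)N1[C@H](Cc2ccccc2)COC1=O | intermediate
16 | (R)-4-benzyl-3-{(2S)-2-[2,2-dimethyl-8-(triisopropylsilyloxy)-2H-chromen-6-yl]-3-(triethylsilyloxy)propanoyl}oxazolidin-2-one | O=C([C@@H](c1cc(O[Si](C(C)C)(C(C)C)C(C)C)c2c(c1)C=CC(C)(C)O2)CO[Si](CC)(CC)CC)N1[C@H](Cc2ccccc2)COC1=O | intermediate
17 | (2R)-2-[2,2-dimethyl-8-(triisopropylsilyloxy)-2H-chromen-6-yl]-3-(triethylsilyloxy)propan-1-ol | OC[C@@H](c1cc(O[Si](C(C)C)(C(C)C)C(C)C)c2c(c1)C=CC(C)(C)O2)CO[Si](CC)(CC)CC | intermediate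
18 | (2S)-2-[2,2-dimethyl-8-(triisopropylsilyloxy)-2H-chromen-6-yl]-3-(triethylsilyloxy)propanal | O=C[C@@H](c1cc(O[Si](C(C)C)(C(C)C)C(C)C)c2c(c1)C=CC(C)(C)O2)CO[Si](CC)(CC)CC | intermediate
19 | 2-chloro-1,1-dimethoxyethane (chloroacetaldehyde dimethyl acetal) | COC(CCl)OC | starting material
20 | lithium methoxyacetylide | [Li+].[C-]#COC | intermediate
21 | lithium (4S)-4-[2,2-dimethyl-8-(triisopropylsilyloxy)-2H-chromen-6-yl]-1-methoxy-5-(triethylsilyloxy)pent-1-yn-3-olate (both C3 epimers) | [Li+].[O-]C(C#COC)[C@@H](c1cc(O[Si](C(C)C)(C(C)C)C(C)C)c2c(c1)C=CC(C)(C)O2)CO[Si](CC)(CC)CC | intermediate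
22 | (4S)-4-[2,2-dimethyl-8-(triisopropylsilyloxy)-2H-chromen-6-yl]-1-methoxy-3,5-bis(triethylsilyloxy)pent-1-yne (both C3 epimers) | COC#CC(O[Si](CC)(CC)CC)[C@@H](c1cc(O[Si](C(C)C)(C(C)C)C(C)C)c2c(c1)C=CC(C)(C)O2)CO[Si](CC)(CC)CC | intermediate
23 | butane-2,3-dione | CC(=O)C(C)=O | starting material
24 | 3-(triisopropylsilyloxy)but-3-en-2-one | CC(=O)C(=C)O[Si](C(C)C)(C(C)C)C(C)C | intermediate
25 | lithium 3-(triisopropylsilyloxy)buta-1,3-dien-2-olate | [Li+].[O-]C(=C)C(=C)O[Si](C(C)C)(C(C)C)C(C)C | intermediate
26 | 1,1,1-trifluoro-5-(triisopropylsilyloxy)hex-5-ene-2,4-dione (drawn as the diketo form) | C=C(O[Si](C(C)C)(C(C)C)C(C)C)C(=O)CC(=O)C(F)(F)F | intermediate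
27 | 1-diazo-3-(triisopropylsilyloxy)but-3-en-2-one | C=C(O[Si](C(C)C)(C(C)C)C(C)C)C(=O)C=[N+]=[N-] | intermediate
28 | 3-(triisopropylsilyloxy)buta-1,3-dien-1-one (vinylketene) | C=C(O[Si](C(C)C)(C(C)C)C(C)C)C=C=O | intermediate
29 | 2-{(2S)-2-[2,2-dimethyl-8-(triisopropylsilyloxy)-2H-chromen-6-yl]-1,3-bis(triethylsilyloxy)propyl}-3-methoxy-4-[1-(triisopropylsilyloxy)ethenyl]cyclobut-2-en-1-one (epimers at the ring CH and the carbinol carbon) | COC1=C(C(O[Si](CC)(CC)CC)[C@@H](c2cc(O[Si](C(C)C)(C(C)C)C(C)C)c3c(c2)C=CC(C)(C)O3)CO[Si](CC)(CC)CC)C(=O)C1C(=C)O[Si](C(C)C)(C(C)C)C(C)C | intermediate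
30 | (3E)-2-{(2S)-2-[2,2-dimethyl-8-(triisopropylsilyloxy)-2H-chromen-6-yl]-1,3-bis(triethylsilyloxy)propyl}-3-methoxy-5-(triisopropylsilyloxy)hexa-1,3,5-trien-1-one (dienylketene) | CO/C(=C/C(=C)O[Si](C(C)C)(C(C)C)C(C)C)C(=C=O)C(O[Si](CC)(CC)CC)[C@@H](c1cc(O[Si](C(C)C)(C(C)C)C(C)C)c2c(c1)C=CC(C)(C)O2)CO[Si](CC)(CC)CC | intermediate
31 | 2-{(2S)-2-[2,2-dimethyl-8-(triisopropylsilyloxy)-2H-chromen-6-yl]-1,3-bis(triethylsilyloxy)propyl}-3-methoxy-5-(triisopropylsilyloxy)cyclohexa-2,4-dien-1-one | COC1=C(C(O[Si](CC)(CC)CC)[C@@H](c2cc(O[Si](C(C)C)(C(C)C)C(C)C)c3c(c2)C=CC(C)(C)O3)CO[Si](CC)(CC)CC)C(=O)CC(O[Si](C(C)C)(C(C)C)C(C)C)=C1 | intermediate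
32 | 2-{(2S)-2-[2,2-dimethyl-8-(triisopropylsilyloxy)-2H-chromen-6-yl]-1,3-bis(triethylsilyloxy)propyl}-3-methoxy-5-(triisopropylsilyloxy)phenol (both C1 epimers) | COc1cc(O[Si](C(C)C)(C(C)C)C(C)C)cc(O)c1C(O[Si](CC)(CC)CC)[C@@H](c1cc(O[Si](C(C)C)(C(C)C)C(C)C)c2c(c1)C=CC(C)(C)O2)CO[Si](CC)(CC)CC | intermediate
33 | 2-{(2S)-2-[2,2-dimethyl-8-(triisopropylsilyloxy)-2H-chromen-6-yl]-1,3-dihydroxypropyl}-3-methoxy-5-(triisopropylsilyloxy)phenol (both C1 epimers) | COc1cc(O[Si](C(C)C)(C(C)C)C(C)C)cc(O)c1C(O)[C@@H](c1cc(O[Si](C(C)C)(C(C)C)C(C)C)c2c(c1)C=CC(C)(C)O2)CO | intermediate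
34 | (3S)-3-[2,2-dimethyl-8-(triisopropylsilyloxy)-2H-chromen-6-yl]-5-methoxy-7-(triisopropylsilyloxy)chroman-4-ol (both C4 epimers) | COc1cc(O[Si](C(C)C)(C(C)C)C(C)C)cc2c1C(O)[C@@H](c1cc(O[Si](C(C)C)(C(C)C)C(C)C)c3c(c1)C=CC(C)(C)O3)CO2 | intermediate
35 | (3S)-3-[2,2-dimethyl-8-(triisopropylsilyloxy)-2H-chromen-6-yl]-5-methoxy-7-(triisopropylsilyloxy)chroman-4-one | COc1cc(O[Si](C(C)C)(C(C)C)C(C)C)cc2c1C(=O)[C@@H](c1cc(O[Si](C(C)C)(C(C)C)C(C)C)c3c(c1)C=CC(C)(C)O3)CO2 | intermediate
36 | (3S)-7-hydroxy-3-(8-hydroxy-2,2-dimethyl-2H-chromen-6-yl)-5-methoxychroman-4-one | COc1cc(O)cc2c1C(=O)[C@@H](c1cc(O)c3c(c1)C=CC(C)(C)O3)CO2 | target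

## Step count and least certain steps

Total step count: 18. Longest linear sequence: 16 steps (steps 1 to 11, then 14 to 18); the two-step branch to 27 (steps 12 and 13) joins at step 14.

Step 14 (key step).
- What may go wrong: inefficient capture of the ketene by the hindered, alpha-branched ynol ether, so that ketene self-reaction or acylation of the product phenol takes over; or thermal loss of silanol from the ortho-hydroxybenzylic silyl ether during the heating phase.
- Fallback (sets out from 13, returns at 33): ring A is brought in ready-made instead of being built. Commercial 2,4-dihydroxy-6-methoxybenzaldehyde is silylated at the non-chelated 4-hydroxyl (TIPSCl, imidazole) to 2-hydroxy-6-methoxy-4-(triisopropylsilyloxy)benzaldehyde F1 and allylated (allyl bromide, K2CO3) to 2-(allyloxy)-6-methoxy-4-(triisopropylsilyloxy)benzaldehyde F2. The dibutylboron enolate of 13 (Bu2BOTf, i-Pr2NEt) is added to F2 in an Evans syn-aldol reaction, which with the (R)-auxiliary should give the (2R,3R)-aldol adduct F3 with the same spatial arrangement at the future C3. LiBH4 removes the auxiliary to give the 1,3-diol allyl ether F4, and Pd(PPh3)4 (zerovalent palladium) with morpholine frees the phenol to give 33 as a single C4 epimer.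

Step 11.
- What may go wrong: enolisation of the alpha-aryl aldehyde by the basic acetylide solution, leading to loss of configuration at C3 or beta-elimination of the silyloxy group; incomplete silylation of the alkoxide is a lesser risk.
- Fallback (sets out from 15, returns at 22): the electrophile is changed from aldehyde to amide. Transamination of 15 with Me(MeO)NH·HCl and AlMe3 gives the Weinreb amide (2S)-2-[2,2-dimethyl-8-(triisopropylsilyloxy)-2H-chromen-6-yl]-3-hydroxy-N-methoxy-N-methylpropanamide F5, and TESCl/imidazole gives its triethylsilyl ether F6. Acetylide 20 adds once to F6, and the chelated adduct releases the ynone (4S)-4-[2,2-dimethyl-8-(triisopropylsilyloxy)-2H-chromen-6-yl]-1-methoxy-5-(triethylsilyloxy)pent-1-yn-3-one F7 only on cold buffered work-up. Luche reduction (NaBH4, CeCl3·7H2O, MeOH/THF, −78 °C) gives the carbinol F8 as both epimers, and TESCl/imidazole gives 22.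

Step 15.
- What may go wrong: acid-promoted ionisation of the C4–O bond, assisted by the free ortho hydroxyl (o-quinone methide formation) and followed by elimination towards C3, which would destroy the stereocentre.
- Fallback (sets out from 32, returns at 34): ring closure and C4 unmasking are reordered. Brief cold treatment (PPTS, MeOH/CH2Cl2, −20 °C) removes only the primary silyl ether to give the primary alcohol F9. Mitsunobu closure (PPh3, DIAD) gives the ring-closed C4 triethylsilyl ether F10, in which the phenol is etherified and no o-quinone methide can form. Pyridine-buffered HF·pyridine in THF then removes the secondary silyl ether to give 34.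

Step 7.
- What may go wrong: Lewis-acid damage to the chromene (cationic oligomerisation or capture of activated formaldehyde by the styrenyl alkene), or incomplete hydroxymethylation.
- Fallback (sets out from 13, returns at 15): no Lewis acid is used. The sodium enolate of 13 (NaN(SiMe3)2, THF, −78 °C) is alkylated with 4-methoxybenzyl chloromethyl ether, with the same facial sense, to give the 4-methoxybenzyl ether F11. DDQ in wet CH2Cl2 (pH 7 buffer) removes the benzyl group to give 15.

Step 18.
- What may go wrong: partial epimerisation at C3 through enolisation of the aryl ketone by phenoxide or fluoride during desilylation.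
- Fallback (sets out from 34, returns at 36): silicon is removed before the ketone exists. TBAF on 34 gives the triol (3S)-3-(8-hydroxy-2,2-dimethyl-2H-chromen-6-yl)-5-methoxychromane-4,7-diol F12, and activated MnO2 in CH2Cl2/acetone should oxidise only the benzylic carbinol to give 36; chemoselectivity over the phenols is the open point of this fallback.

## Further compounds

F1 | step 14 | 2-hydroxy-6-methoxy-4-(triisopropylsilyloxy)benzaldehyde | O=Cc1c(O)cc(O[Si](C(C)C)(C(C)C)C(C)C)cc1OC
F2 | step 14 | 2-(allyloxy)-6-methoxy-4-(triisopropylsilyloxy)benzaldehyde | O=Cc1c(OCC=C)cc(O[Si](C(C)C)(C(C)C)C(C)C)cc1OC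
F3 | step 14 | (R)-4-benzyl-3-{(2R,3R)-3-[2-(allyloxy)-6-methoxy-4-(triisopropylsilyloxy)phenyl]-2-[2,2-dimethyl-8-(triisopropylsilyloxy)-2H-chromen-6-yl]-3-hydroxypropanoyl}oxazolidin-2-one | O=C(N1[C@H](Cc2ccccc2)COC1=O)[C@H](c1cc(O[Si](C(C)C)(C(C)C)C(C)C)c2c(c1)C=CC(C)(C)O2)[C@@H](O)c1c(OCC=C)cc(O[Si](C(C)C)(C(C)C)C(C)C)cc1OC
F4 | step 14 | (1R,2S)-1-[2-(allyloxy)-6-methoxy-4-(triisopropylsilyloxy)phenyl]-2-[2,2-dimethyl-8-(triisopropylsilyloxy)-2H-chromen-6-yl]propane-1,3-diol | OC[C@H](c1cc(O[Si](C(C)C)(C(C)C)C(C)C)c2c(c1)C=CC(C)(C)O2)[C@@H](O)c1c(OCC=C)cc(O[Si](C(C)C)(C(C)C)C(C)C)cc1OC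
F5 | step 11 | (2S)-2-[2,2-dimethyl-8-(triisopropylsilyloxy)-2H-chromen-6-yl]-3-hydroxy-N-methoxy-N-methylpropanamide | CON(C)C(=O)[C@@H](c1cc(O[Si](C(C)C)(C(C)C)C(C)C)c2c(c1)C=CC(C)(C)O2)CO
F6 | step 11 | (2S)-2-[2,2-dimethyl-8-(triisopropylsilyloxy)-2H-chromen-6-yl]-N-methoxy-N-methyl-3-(triethylsilyloxy)propanamide | CON(C)C(=O)[C@@H](c1cc(O[Si](C(C)C)(C(C)C)C(C)C)c2c(c1)C=CC(C)(C)O2)CO[Si](CC)(CC)CC
F7 | step 11 | (4S)-4-[2,2-dimethyl-8-(triisopropylsilyloxy)-2H-chromen-6-yl]-1-methoxy-5-(triethylsilyloxy)pent-1-yn-3-one | COC#CC(=O)[C@@H](c1cc(O[Si](C(C)C)(C(C)C)C(C)C)c2c(c1)C=CC(C)(C)O2)CO[Si](CC)(CC)CC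
F8 | step 11 | (4S)-4-[2,2-dimethyl-8-(triisopropylsilyloxy)-2H-chromen-6-yl]-1-methoxy-5-(triethylsilyloxy)pent-1-yn-3-ol (both C3 epimers) | COC#CC(O)[C@@H](c1cc(O[Si](C(C)C)(C(C)C)C(C)C)c2c(c1)C=CC(C)(C)O2)CO[Si](CC)(CC)CC
F9 | step 15 | 2-{(2S)-2-[2,2-dimethyl-8-(triisopropylsilyloxy)-2H-chromen-6-yl]-3-hydroxy-1-(triethylsilyloxy)propyl}-3-methoxy-5-(triisopropylsilyloxy)phenol (both C1 epimers) | COc1cc(O[Si](C(C)C)(C(C)C)C(C)C)cc(O)c1C(O[Si](CC)(CC)CC)[C@@H](c1cc(O[Si](C(C)C)(C(C)C)C(C)C)c2c(c1)C=CC(C)(C)O2)CO
F10 | step 15 | (3S)-3-[2,2-dimethyl-8-(triisopropylsilyloxy)-2H-chromen-6-yl]-5-methoxy-4-(triethylsilyloxy)-7-(triisopropylsilyloxy)chromane (both C4 epimers) | COc1cc(O[Si](C(C)C)(C(C)C)C(C)C)cc2c1C(O[Si](CC)(CC)CC)[C@@H](c1cc(O[Si](C(C)C)(C(C)C)C(C)C)c3c(c1)C=CC(C)(C)O3)CO2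
F11 | step 7 | (R)-4-benzyl-3-{(2S)-2-[2,2-dimethyl-8-(triisopropylsilyloxy)-2H-chromen-6-yl]-3-[(4-methoxybenzyl)oxy]propanoyl}oxazolidin-2-one | O=C([C@@H](c1cc(O[Si](C(C)C)(C(C)C)C(C)C)c2c(c1)C=CC(C)(C)O2)COCc1ccc(OC)cc1)N1[C@H](Cc2ccccc2)COC1=O
F12 | step 18 | (3S)-3-(8-hydroxy-2,2-dimethyl-2H-chromen-6-yl)-5-methoxychromane-4,7-diol (both C4 epimers) | COc1cc(O)cc2c1C(O)[C@@H](c1cc(O)c3c(c1)C=CC(C)(C)O3)CO2
A1 | alternative 1 | 5-methoxy-2,2-dimethyl-7-(triisopropylsilyloxy)-4H-1,3-benzodioxin-4-one | COc1cc(O[Si](C(C)C)(C(C)C)C(C)C)cc2OC(C)(C)OC(=O)c12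
A2 | alternative 1 | tert-butyl{5-(2-methoxyethenyl)-2-[(2-methylbut-3-yn-2-yl)oxy]phenoxy}dimethylsilane | COC=Cc1ccc(OC(C)(C)C#C)c(O[Si](C)(C)C(C)(C)C)c1
A3 | alternative 1 | 3-methoxy-2-(oxomethylidene)-5-(triisopropylsilyloxy)cyclohexa-3,5-dien-1-one (quinoketene) | COC1=CC(O[Si](C(C)C)(C(C)C)C(C)C)=CC(=O)C1=C=O
A4 | alternative 1 | 3-{3-(tert-butyldimethylsilyloxy)-4-[(2-methylbut-3-yn-2-yl)oxy]phenyl}-5-methoxy-7-(triisopropylsilyloxy)-4H-chromen-4-one | COc1cc(O[Si](C(C)C)(C(C)C)C(C)C)cc2occ(-c3ccc(OC(C)(C)C#C)c(O[Si](C)(C)C(C)(C)C)c3)c(=O)c12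
A5 | alternative 2 | 2-diazo-2-[8-(tert-butyldimethylsilyloxy)-2,2-dimethyl-2H-chromen-6-yl]-1-[4-(tert-butyldimethylsilyloxy)-2,6-dimethoxyphenyl]ethan-1-one | COc1cc(O[Si](C)(C)C(C)(C)C)cc(OC)c1C(=O)C(=[N+]=[N-])c1cc(O[Si](C)(C)C(C)(C)C)c2c(c1)C=CC(C)(C)O2
A6 | alternative 2 | (3S)-7-(tert-butyldimethylsilyloxy)-3-[8-(tert-butyldimethylsilyloxy)-2,2-dimethyl-2H-chromen-6-yl]-5-methoxychroman-4-one | COc1cc(O[Si](C)(C)C(C)(C)C)cc2c1C(=O)[C@@H](c1cc(O[Si](C)(C)C(C)(C)C)c3c(c1)C=CC(C)(C)O3)CO2
A7 | alternative 3 | 2-{2-[8-(tert-butyldimethylsilyloxy)-2,2-dimethyl-2H-chromen-6-yl]-2-chloroethoxy}-6-methoxy-4-(triisopropylsilyloxy)benzoyl chloride (racemic) | COc1cc(O[Si](C(C)C)(C(C)C)C(C)C)cc(OCC(Cl)c2cc(O[Si](C)(C)C(C)(C)C)c3c(c2)C=CC(C)(C)O3)c1C(Cl)=O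
A8 | alternative 3 | (3S)-3-[8-(tert-butyldimethylsilyloxy)-2,2-dimethyl-2H-chromen-6-yl]-5-methoxy-7-(triisopropylsilyloxy)chroman-4-one | COc1cc(O[Si](C(C)C)(C(C)C)C(C)C)cc2c1C(=O)[C@@H](c1cc(O[Si](C)(C)C(C)(C)C)c3c(c1)C=CC(C)(C)O3)CO2
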